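In this closed, stirred vessel, substrate and reagent react by parallel steps, and the target can then take up a second substrate.

    substrate + reagent → target (k1 = 2.0 × 10⁻⁴ L mol⁻¹ s⁻¹)
    substrate + reagent → isomer of the product (k2 = 1.5 × 10⁻⁴ L mol⁻¹ s⁻¹)
    substrate + reagent → second isomer (k3 = 9.0 × 10⁻⁵ L mol⁻¹ s⁻¹)
    substrate + target → side product (k4 = 4.1 × 10⁻⁴ L mol⁻¹ s⁻¹)

substrate 0.86 M; reagent 0.688 M; time 6.0 h

- in percentages every species weighs as the substrate in it: one side product counts as two
- the reaction counts as stopped when no species that holds the substrate changes by six tenths of a point or more over the second half of the time
- run time (flask): 6.0 h

* at 6.0 h, what has stopped the reaction, if anything has (all of the substrate has reacted / the reagent has run out first / it is still moving / forward and back rates have come level)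
* how much target there is at 6.0 h, in percent of the substrate charged
* how much side product there is at 6.0 h, in percent of the substrate charged
* how much isomer of the product there is at 6.0 h, in percent of the substrate charged

Count turnovers of reagent. The parallel steps share one rate law, [substrate][reagent], so each mole of reagent spent gives isomer of the product in a fixed share, the isomer share 34.1 %: its constant over the sum of the parallel constants. That is a selectivity, and the target's share is 45.5 %.

Two extreme versions can be solved in the head, each being plain second-order kinetics. In the first, target is consumed at once, so each turnover costs one substrate plus the target's share of a second substrate. In the second, target survives.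

| Version at 6.0 h | [reagent] | Target | Side product | Isomer of the product |
|---|---|---|---|---|
| Target consumed at once | 0.125 M | none | 59.5 % | 22.3 % |
| Target survives | 0.0318 M | 34.7 % | none | 26.0 % |

This flask lies between them, because the side-product constant is comparable with the parallel sum. You can take the midpoint, [reagent] = 0.0784 M. Dividing the target's rate by the reagent's cancels [substrate], so that reagent level gives [target] = 0.0834 M. My reckoning is therefore target 9.70 %, side product 45.0 % and isomer of the product 24.2 %. With [substrate] = 0.0567 M beside that reagent and no step running back, my verdict is: it is still moving.

The forecast says it is still moving, with target 9.9 %, side product 44.4 % and isomer of the product 24 %, and calls the target “a small intermediate that is rapidly consumed into side product”.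

The simulation gives it is still moving, with target 9.89 %, side product 44.3 % and isomer of the product 24.0 %. In this flask, target is made 1.81 times as fast as it is used at 0.551 h, but that ratio is 0.467 at 6.00 h. The target has meanwhile gone from 12.1 % at 3.00 h to 9.89 %. The isomer share times the reagent spent gives 24.0 % here. With 0.21 M of substrate, 71.5 % of the reagent remains, so the share gives 31.8 %, and that flask holds 31.8 %.

The rate constants are assumed; no experiment stands behind them.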